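## Retrosynthetic overview

1. **Feature.** The benzene ring of the benzofuranone (C3a, C4, C5, C6, C7, C7a) carries no hydrogen. Its C4–OMe and C7a–O are meta to each other across C3a, which is the pattern left by the oxygen-bearing carbon of an alkoxyalkyne and the carbonyl carbon of a ketene.
2. **Last operations, read backwards.** The C6/C7 catechol comes from an isopropyl and a benzyl ether, the C5 ketone from a MOM-protected benzylic carbinol, and the lactone bond O1–C2 from the C7a phenol and a methyl (Z)-cinnamate arm on C3a.
3. **Key disconnection, C7a–C3a and C4–C5.** This leads back to a 2-alkyl-3,4-dialkoxycyclobutenone (C7a, C5, C6, C7) and a methoxyethynyl cinnamate (C3a, C4 and the complete arm).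
4. **Fragments.** The cyclobutenone comes from diisopropyl squarate and the α-alkoxyalkyllithium derived from 3-phenylpropanal. The enynyl ether comes from methyl phenylpropiolate (syn hydrostannation sets the alkene) and the acetylide made from chloroacetaldehyde dimethyl acetal.
5. **Ring order.** The benzene ring forms first (step 9), the lactone ring second (step 10).

Key step: step 9

Assumption: the target has no stereocentre and is achiral, so "single enantiomer" is read as the single (Z) isomer of the C3 benzylidene group. All sp3 centres of the intermediates are racemic (one isomer drawn) and are erased before the end.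

## Route

Step 1
Reactants: 1 3-phenylpropanal
Product: 2 3-phenyl-1-(tributylstannyl)propan-1-ol (racemic)
Conditions: Bu3SnH, LDA, THF, 0 °C; 1, −78 °C; aq NH4Cl; crude used at once
Reagents that add atoms: tributyltin hydride, CCCC[SnH](CCCC)CCCC
Why: 1,2-addition of tributylstannyllithium to an unhindered aldehyde is a standard entry to α-hydroxystannanes; the carbinol centre forms as a racemate, which is harmless because this carbon ends as the C5 ketone carbon.

Step 2
Reactants: 2 3-phenyl-1-(tributylstannyl)propan-1-ol
Product: 3 tributyl[1-(methoxymethoxy)-3-phenylpropyl]stannane (racemic)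
Conditions: MOMCl, i-Pr2NEt, CH2Cl2, 0 °C → rt
Reagents that add atoms: chloromethyl methyl ether, COCCl
Why: MOM protection under amine base stabilises the labile α-hydroxystannane and supplies the ether oxygen that keeps the later carbanion stable at low temperature.

Step 3
Reactants: 3 tributyl[1-(methoxymethoxy)-3-phenylpropyl]stannane; 4 diisopropyl squarate
Product: 8 3-isopropoxy-4-[1-(methoxymethoxy)-3-phenylpropyl]cyclobut-3-ene-1,2-dione (racemic), via α-alkoxyalkyllithium 5 (not isolated), via lithium alkoxide adduct 6 (not isolated), via tertiary trifluoroacetate 7 (not isolated)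
Conditions: 3, n-BuLi, THF, −78 °C; added to 4, THF, −78 °C; (CF3CO)2O, −78 °C; H2O, → rt
Reagents that add atoms: water, O
Why: Tin–lithium exchange gives the α-alkoxyalkyllithium, which should add 1,2 to one squarate carbonyl, and O-trifluoroacetylation followed by water triggers the usual ionisation–hydrolysis of such adducts to the 3-alkoxy-4-alkylcyclobutenedione without mineral acid that could touch the MOM ether.

Step 4
Reactants: 8 3-isopropoxy-4-[1-(methoxymethoxy)-3-phenylpropyl]cyclobut-3-ene-1,2-dione
Product: 9 4-hydroxy-3-isopropoxy-2-[1-(methoxymethoxy)-3-phenylpropyl]cyclobut-2-en-1-one (racemic diastereomer mixture)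
Conditions: LiAlH(Ot-Bu)3, THF, −78 → −40 °C; H2O
Reagents that add atoms: none
Why: The carbonyl next to the alkyl-bearing carbon is a vinylogous ester and the one next to C–Oi-Pr is ketone-like, so a mild bulky hydride (chemoselective 1,2-reduction) should attack only the latter; the new centre forms as a diastereomer mixture and later becomes aromatic C7.

Step 5
Reactants: 9 4-hydroxy-3-isopropoxy-2-[1-(methoxymethoxy)-3-phenylpropyl]cyclobut-2-en-1-one
Product: 10 4-(benzyloxy)-3-isopropoxy-2-[1-(methoxymethoxy)-3-phenylpropyl]cyclobut-2-en-1-one (racemic diastereomer mixture)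
Conditions: BnOC(=NH)CCl3, TfOH (5 mol %), CH2Cl2–cyclohexane, 0 °C
Reagents that add atoms: benzyl 2,2,2-trichloroacetimidate, N=C(OCc1ccccc1)C(Cl)(Cl)Cl
Why: Acid-catalysed trichloroacetimidate benzylation avoids the alkoxide of 9, which would ring-open, and puts on the future C7 oxygen a group that outlasts acetal cleavage and oxidation (a free C7–OH would be para to C4–OMe, an easily oxidised hydroquinone monoether) yet falls to BCl3 together with the isopropyl ether.

Step 6
Reactants: 11 methyl phenylpropiolate
Product: 12 methyl (E)-3-phenyl-2-(tributylstannyl)acrylate (phenyl cis to CO2Me, tin trans to phenyl)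
Conditions: Bu3SnH, Pd(PPh3)4 (2 mol %), THF, 0 °C → rt
Reagents that add atoms: tributyltin hydride, CCCC[SnH](CCCC)CCCC
Why: Pd(0)-catalysed hydrostannation of an alkynoate is a syn addition that places tin α to the ester, so the phenyl group is locked cis to CO2Me, the geometry of the target alkene.

Step 7
Reactants: 12 methyl (E)-3-phenyl-2-(tributylstannyl)acrylate
Product: 13 methyl (E)-2-iodo-3-phenylacrylate (iodine trans to phenyl)
Conditions: I2 (1.0 equiv), CH2Cl2, 0 °C, dark
Reagents that add atoms: iodine, II
Why: Iododestannylation is an electrophilic substitution at sp2 carbon that proceeds with retention, and one equivalent of iodine in the cold and dark limits iodine-catalysed isomerisation to the more stable geometric isomer.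

Step 8
Reactants: 13 methyl (E)-2-iodo-3-phenylacrylate; 14 chloroacetaldehyde dimethyl acetal
Product: 17 methyl (Z)-2-(methoxyethynyl)-3-phenylacrylate (alkyne trans to phenyl), via lithium methoxyacetylide 15 (not isolated), via methoxyethynylzinc chloride 16 (not isolated)
Conditions: 14, LiNEt2 (3 equiv, from Et2NH/n-BuLi), THF, 0 °C; ZnCl2, 0 °C; 13, Pd(PPh3)4 (5 mol %), rt; chromatography on Et3N-washed SiO2
Reagents that add atoms: none
Why: Double elimination and deprotonation of the chloroacetal give the acetylide, and Negishi coupling of the derived alkoxyethynylzinc halide with an alkenyl iodide proceeds with retention at sp2 carbon and tolerates the ester, the methoxide in the medium being degenerate with the methyl ester.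

Step 9
Reactants: 10 4-(benzyloxy)-3-isopropoxy-2-[1-(methoxymethoxy)-3-phenylpropyl]cyclobut-2-en-1-one; 17 methyl (Z)-2-(methoxyethynyl)-3-phenylacrylate
Product: 22 methyl (Z)-2-{3-(benzyloxy)-2-hydroxy-4-isopropoxy-6-methoxy-5-[1-(methoxymethoxy)-3-phenylpropyl]phenyl}-3-phenylacrylate (racemic), via vinylketene 18 (not isolated), via 4-vinylcyclobutenone 19 (not isolated), via dienylketene 20 (not isolated), via cyclohexadienone 21 (not isolated)
Conditions: 17 (1.3 equiv), toluene (0.5 M), 4 Å MS, Ar, sealed tube, 80 °C then 110 °C
Reagents that add atoms: none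
Why: Heating should cleave C7a–C7 of 10 by conrotatory 4π opening, the benzyloxy donor turning outward, to give vinylketene 18, whose carbonyl carbon (C7a) is attacked by the carbon-substituted alkyne carbon of 17 (C3a) while the ketene α-carbon (C5) bonds to the methoxy-bearing carbon (C4) in a net [2+2] addition. The 4-vinylcyclobutenone 19 should reopen reversibly at C7a–C5 to dienylketene 20, which closes the only new ring, the six-membered carbocycle, by disrotatory 6π electrocyclisation of C7 onto C7a, and dienone 21 tautomerises irreversibly to phenol 22. This is the Danheiser benzannulation of a cyclobutenone and an alkoxyalkyne, the established route to resorcinol monoethers, and a methyl ynol ether is used because it cannot fragment by retro-ene loss of an alkene at these temperatures. No lasting stereocentre is made: the centres of 19 and 21 vanish on aromatisation and the carbinol centre is a racemic spectator. The step needs regioselectivity in the [2+2] event, which the polarity match between the ketene carbonyl carbon and the β-carbon of the ynol ether secures, and chemoselectivity for the alkyne over the acrylate C=C, which follows from the preference of ketenes for electron-rich π bonds. The arm keeps its geometry because its phenyl is trans to C3a and cannot reach C7a of 20 for a competing naphthol-forming closure, and the four ring oxygens emerge differentiated as methyl (C4), isopropyl (C6), benzyl (C7) and free OH (C7a).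

Step 10
Reactants: 22 methyl (Z)-2-{3-(benzyloxy)-2-hydroxy-4-isopropoxy-6-methoxy-5-[1-(methoxymethoxy)-3-phenylpropyl]phenyl}-3-phenylacrylate
Product: 23 (Z)-3-benzylidene-7-(benzyloxy)-6-isopropoxy-4-methoxy-5-[1-(methoxymethoxy)-3-phenylpropyl]benzofuran-2(3H)-one (racemic)
Conditions: CSA (10 mol %), 5 Å MS, toluene, 70 °C
Reagents that add atoms: none
Why: Acid-catalysed intramolecular transesterification (5-exo-trig lactonisation) of the C7a phenol onto the neighbouring ester closes the furanone ring, is driven by uptake of methanol, leaves the alkene untouched (phenyl away from C4–OMe is also the less crowded isomer) and turns the oxygen para to the benzylic carbon into a weaker donor before the acetal is cleaved.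

Step 11
Reactants: 23 (Z)-3-benzylidene-7-(benzyloxy)-6-isopropoxy-4-methoxy-5-[1-(methoxymethoxy)-3-phenylpropyl]benzofuran-2(3H)-one
Product: 25 (Z)-3-benzylidene-7-(benzyloxy)-5-(1-hydroxy-3-phenylpropyl)-6-isopropoxy-4-methoxybenzofuran-2(3H)-one (racemic), via bromomethyl ether 24 (not isolated)
Conditions: Me2BBr, CH2Cl2, −78 °C; then THF–sat. aq NaHCO3, rt
Reagents that add atoms: none
Why: Dimethylboron bromide cleaves MOM ethers at the acetal carbon at −78 °C (Lewis-acid acetal cleavage to a bromomethyl ether that hydrolyses on basic work-up), conditions under which aryl benzyl, isopropyl and methyl ethers and the lactone are inert and protic ionisation of the benzylic C–O bond is avoided.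

Step 12
Reactants: 25 (Z)-3-benzylidene-7-(benzyloxy)-5-(1-hydroxy-3-phenylpropyl)-6-isopropoxy-4-methoxybenzofuran-2(3H)-one
Product: 26 (Z)-3-benzylidene-7-(benzyloxy)-6-isopropoxy-4-methoxy-5-(3-phenylpropanoyl)benzofuran-2(3H)-one
Conditions: Dess–Martin periodinane, CH2Cl2, 0 °C → rt
Reagents that add atoms: none
Why: Dess–Martin oxidation converts hindered secondary benzylic alcohols into ketones under neutral conditions, and with every phenolic oxygen still masked no quinone-forming pathway is open; the last stereocentre disappears here.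

Step 13
Reactants: 26 (Z)-3-benzylidene-7-(benzyloxy)-6-isopropoxy-4-methoxy-5-(3-phenylpropanoyl)benzofuran-2(3H)-one
Product: 27 (Z)-3-benzylidene-6,7-dihydroxy-4-methoxy-5-(3-phenylpropanoyl)benzofuran-2(3H)-one
Conditions: BCl3, C6HMe5, CH2Cl2, −78 → 0 °C; H2O
Reagents that add atoms: none
Why: BCl3 dealkylation cleaves aryl benzyl ethers (cation trapped by pentamethylbenzene) and aryl isopropyl ethers much faster than aryl methyl ethers, and once the C6 oxygen is freed its boron chelate to the C5 ketone blocks carbonyl-assisted attack on C4–OMe.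

## Compound list

1 | 3-phenylpropanal | O=CCCc1ccccc1 | starting material
2 | 3-phenyl-1-(tributylstannyl)propan-1-ol (racemic, one enantiomer drawn) | CCCC[Sn](CCCC)(CCCC)[C@@H](CCc1ccccc1)O | intermediate
3 | tributyl[1-(methoxymethoxy)-3-phenylpropyl]stannane (racemic, one enantiomer drawn) | CCCC[Sn](CCCC)(CCCC)[C@@H](CCc1ccccc1)OCOC | intermediate
4 | diisopropyl squarate | CC(C)OC1=C(OC(C)C)C(=O)C1=O | starting material
5 | [1-(methoxymethoxy)-3-phenylpropyl]lithium (racemic, one enantiomer drawn) | [Li][C@@H](CCc1ccccc1)OCOC | intermediate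
6 | lithium 2,3-diisopropoxy-1-[1-(methoxymethoxy)-3-phenylpropyl]-4-oxocyclobut-2-en-1-olate (one isomer drawn) | CC(C)OC1=C(OC(C)C)[C@@]([O-])([C@@H](CCc2ccccc2)OCOC)C1=O.[Li+] | intermediate
7 | 2,3-diisopropoxy-1-[1-(methoxymethoxy)-3-phenylpropyl]-4-oxocyclobut-2-en-1-yl trifluoroacetate (one isomer drawn) | CC(C)OC1=C(OC(C)C)[C@@](OC(=O)C(F)(F)F)([C@@H](CCc2ccccc2)OCOC)C1=O | intermediate
8 | 3-isopropoxy-4-[1-(methoxymethoxy)-3-phenylpropyl]cyclobut-3-ene-1,2-dione (racemic, one enantiomer drawn) | O=C1C(=O)C(OC(C)C)=C1[C@@H](CCc1ccccc1)OCOC | intermediate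
9 | 4-hydroxy-3-isopropoxy-2-[1-(methoxymethoxy)-3-phenylpropyl]cyclobut-2-en-1-one (racemic diastereomer mixture, one isomer drawn) | O=C1C([C@@H](CCc2ccccc2)OCOC)=C(OC(C)C)[C@H]1O | intermediate
10 | 4-(benzyloxy)-3-isopropoxy-2-[1-(methoxymethoxy)-3-phenylpropyl]cyclobut-2-en-1-one (racemic diastereomer mixture, one isomer drawn) | O=C1C([C@@H](CCc2ccccc2)OCOC)=C(OC(C)C)[C@H]1OCc1ccccc1 | intermediate
11 | methyl phenylpropiolate | COC(=O)C#Cc1ccccc1 | starting material
12 | methyl (E)-3-phenyl-2-(tributylstannyl)acrylate | CCCC[Sn](CCCC)(CCCC)/C(C(=O)OC)=C/c1ccccc1 | intermediate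
13 | methyl (E)-2-iodo-3-phenylacrylate | I/C(C(=O)OC)=C/c1ccccc1 | intermediate
14 | chloroacetaldehyde dimethyl acetal | COC(CCl)OC | starting material
15 | lithium methoxyacetylide | [Li]C#COC | intermediate
16 | methoxyethynylzinc chloride | COC#C[Zn]Cl | intermediate
17 | methyl (Z)-2-(methoxyethynyl)-3-phenylacrylate | COC#C/C(C(=O)OC)=C/c1ccccc1 | intermediate
18 | vinylketene: 4-(benzyloxy)-3-isopropoxy-2-[1-(methoxymethoxy)-3-phenylpropyl]buta-1,3-dien-1-one, BnO trans to the ketene carbon | O=C=C([C@@H](CCc1ccccc1)OCOC)/C(OC(C)C)=C/OCc1ccccc1 | intermediate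
19 | methyl (Z)-2-{3-[(Z)-2-(benzyloxy)-1-isopropoxyvinyl]-2-methoxy-3-[1-(methoxymethoxy)-3-phenylpropyl]-4-oxocyclobut-1-en-1-yl}-3-phenylacrylate (one isomer drawn) | O=C1C(/C(C(=O)OC)=C/c2ccccc2)=C(OC)[C@@]1([C@@H](CCc2ccccc2)OCOC)/C(OC(C)C)=C/OCc1ccccc1 | intermediate
20 | dienylketene O=C7a=C3a(arm)–C4(OMe)=C5(side chain)–C6(Oi-Pr)=C7H(OBn), C3a and C6 cis on C4=C5, BnO trans to C5 | O=C=C(/C(C(=O)OC)=C/c1ccccc1)/C(OC)=C(\C(OC(C)C)=C\OCc1ccccc1)[C@@H](CCc1ccccc1)OCOC | intermediate
21 | cyclohexa-2,4-dienone tautomer of 22 (H and OBn on C7, one isomer drawn) | O=C1C(/C(C(=O)OC)=C/c2ccccc2)=C(OC)C([C@@H](CCc2ccccc2)OCOC)=C(OC(C)C)[C@H]1OCc1ccccc1 | intermediate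
22 | methyl (Z)-2-{3-(benzyloxy)-2-hydroxy-4-isopropoxy-6-methoxy-5-[1-(methoxymethoxy)-3-phenylpropyl]phenyl}-3-phenylacrylate (racemic, one enantiomer drawn) | COc1c([C@@H](CCc2ccccc2)OCOC)c(OC(C)C)c(OCc2ccccc2)c(O)c1/C(C(=O)OC)=C/c1ccccc1 | intermediate
23 | (Z)-3-benzylidene-7-(benzyloxy)-6-isopropoxy-4-methoxy-5-[1-(methoxymethoxy)-3-phenylpropyl]benzofuran-2(3H)-one (racemic, one enantiomer drawn) | COc1c([C@@H](CCc2ccccc2)OCOC)c(OC(C)C)c(OCc2ccccc2)c2c1/C(=C/c1ccccc1)C(=O)O2 | intermediate
24 | (Z)-3-benzylidene-7-(benzyloxy)-5-[1-(bromomethoxy)-3-phenylpropyl]-6-isopropoxy-4-methoxybenzofuran-2(3H)-one (racemic, one enantiomer drawn) | COc1c([C@@H](CCc2ccccc2)OCBr)c(OC(C)C)c(OCc2ccccc2)c2c1/C(=C/c1ccccc1)C(=O)O2 | intermediate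
25 | (Z)-3-benzylidene-7-(benzyloxy)-5-(1-hydroxy-3-phenylpropyl)-6-isopropoxy-4-methoxybenzofuran-2(3H)-one (racemic, one enantiomer drawn) | COc1c([C@@H](CCc2ccccc2)O)c(OC(C)C)c(OCc2ccccc2)c2c1/C(=C/c1ccccc1)C(=O)O2 | intermediate
26 | (Z)-3-benzylidene-7-(benzyloxy)-6-isopropoxy-4-methoxy-5-(3-phenylpropanoyl)benzofuran-2(3H)-one | COc1c(C(=O)CCc2ccccc2)c(OC(C)C)c(OCc2ccccc2)c2c1/C(=C/c1ccccc1)C(=O)O2 | intermediate
27 | (Z)-3-benzylidene-6,7-dihydroxy-4-methoxy-5-(3-phenylpropanoyl)benzofuran-2(3H)-one | COc1c(C(=O)CCc2ccccc2)c(O)c(O)c2c1/C(=C/c1ccccc1)C(=O)O2 | target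

## Step count and risks

Total step count: 13. Longest linear sequence: 10 steps (steps 1–5 and 9–13). The enynyl ether branch takes 3 steps (6–8).

**First risk, step 9.** The ketene terminus of 18 is fully substituted and carries a branched side chain, and the alkyne is disubstituted and conjugated, so the [2+2] addition may be too slow.

- Ketene dimerisation could then dominate.
- The product phenol could be acylated by the ketene.
- Methanol released through premature lactonisation could capture the ketene.
- The ynol ether could decay thermally.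

The fallback sets out from 10, 12 and 14 and comes back at 22.

- Acetal 14 would be treated with NaNH2 in liquid NH3 to give sodium methoxyacetylide F1. Protonation with water and distillation would give methoxyacetylene F2, a small terminal alkoxyalkyne of the proven class.
- Heating F2 with 10 in toluene in a sealed tube would run the same cascade. It passes through 18, the 4-vinylcyclobutenone F3, the dienylketene F4 and the cyclohexadienone F5 to the pentasubstituted phenol F6, which has hydrogen at C3a.
- NIS in MeCN at 0 °C would iodinate this single free and strongly activated position to give the iodophenol F7.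
- A copper-assisted Stille coupling of F7 with stannane 12 (Pd(PPh3)4, CuI, DMF) would form the C3a–arm bond with retention of the alkene geometry and deliver 22.

**Second risk, step 8.** Amine and methoxide in the acetylide solution may isomerise the less stable (E)-iodide by reversible conjugate addition, and the acid-sensitive ynol ether may be hydrated during coupling or isolation.

The fallback sets out from 14 and 13 and comes back at 17.

- Acetylide 15, made from 14 as before, would be quenched with Bu3SnCl and the product distilled to give tributyl(methoxyethynyl)stannane F8, a storable reagent free of base.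
- Stille coupling of F8 with 13 under neutral, amine- and salt-free conditions (Pd2(dba)3, AsPh3, DMF, rt) would give 17.

**Third risk, step 11.** Ionisation of the benzylic C–O bond, which is flanked by two ortho alkoxy groups, may compete with cleavage at the acetal carbon. That would lead to elimination along the side chain or to benzylic substitution.

The fallback sets out from 23 and comes back at 26, replacing steps 11 and 12.

- DDQ in CH2Cl2–pH 7 buffer would abstract the benzylic hydride from the electron-rich arene, the reaction type used for oxidative cleavage of alkoxybenzyl ethers.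
- Water would add to the oxocarbenium ion to give the hemiketal F9, which collapses to ketone 26.
- Loss of a proton from the cation would give an enol ether that hydrolyses to the same ketone, so the side reactions converge on 26.

## Further compounds

F1 | step 9 | sodium methoxyacetylide | [Na+].[C-]#COC
F2 | step 9 | methoxyacetylene | C#COC
F3 | step 9 | 4-[(Z)-2-(benzyloxy)-1-isopropoxyvinyl]-3-methoxy-4-[1-(methoxymethoxy)-3-phenylpropyl]cyclobut-2-en-1-one (one isomer drawn) | O=C1C=C(OC)[C@@]1([C@@H](CCc2ccccc2)OCOC)/C(OC(C)C)=C/OCc1ccccc1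
F4 | step 9 | dienylketene with hydrogen on C3a (C3a and C6 cis on C4=C5, BnO trans to C5) | O=C=C/C(OC)=C(\C(OC(C)C)=C\OCc1ccccc1)[C@@H](CCc1ccccc1)OCOC
F5 | step 9 | 6-(benzyloxy)-5-isopropoxy-3-methoxy-4-[1-(methoxymethoxy)-3-phenylpropyl]cyclohexa-2,4-dien-1-one (one isomer drawn) | O=C1C=C(OC)C([C@@H](CCc2ccccc2)OCOC)=C(OC(C)C)[C@H]1OCc1ccccc1
F6 | step 9 | 2-(benzyloxy)-3-isopropoxy-5-methoxy-4-[1-(methoxymethoxy)-3-phenylpropyl]phenol (racemic, one enantiomer drawn) | COc1cc(O)c(OCc2ccccc2)c(OC(C)C)c1[C@@H](CCc1ccccc1)OCOC
F7 | step 9 | 2-(benzyloxy)-6-iodo-3-isopropoxy-5-methoxy-4-[1-(methoxymethoxy)-3-phenylpropyl]phenol (racemic, one enantiomer drawn) | COc1c(I)c(O)c(OCc2ccccc2)c(OC(C)C)c1[C@@H](CCc1ccccc1)OCOC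
F8 | step 8 | tributyl(methoxyethynyl)stannane | COC#C[Sn](CCCC)(CCCC)CCCC
F9 | step 11 | (Z)-3-benzylidene-7-(benzyloxy)-5-[1-hydroxy-1-(methoxymethoxy)-3-phenylpropyl]-6-isopropoxy-4-methoxybenzofuran-2(3H)-one (racemic, one enantiomer drawn) | COc1c([C@](O)(CCc2ccccc2)OCOC)c(OC(C)C)c(OCc2ccccc2)c2c1/C(=C/c1ccccc1)C(=O)O2
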